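**Retrosynthetic overview**
1. Target ⇒ O-acetylation of the hydroxy acid, whose (4Z)-trisubstituted allylic alcohol comes from a three-component β-oxido-ylide olefination (phosphonium acid + 3-(furan-3-yl)propanal + formaldehyde).
2. Phosphonium acid ⇒ (R)-2-(4-chlorobutyl)-6-methylhept-5-enoic acid ⇒ its N-benzyl-N-phenyl amide (amide → aldehyde → acid).
3. Key C–C bond: C2–homoprenyl, formed with the α-carbon of the carboxyl unit as the electrophile (enolonium equivalent, racemic α-bromo amide) and homoprenylzinc bromide under chiral nickel catalysis; this step alone sets the stereocentre.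
4. α-Bromo amide ⇒ 6-chlorohexanoyl chloride + N-benzylaniline; aldehyde ⇒ 3-bromofuran + oxetane.
5. No ring is formed; the furan is bought intact as 3-bromofuran.

Assumption: for this catalyst class (R)-i-Pr-Pybox is taken to give the (S)-amide when the zinc-derived chain outranks the resident α-chain, so 2,6-bis[(4S)-4-isopropyl-4,5-dihydrooxazol-2-yl]pyridine ((S)-i-Pr-Pybox) is used to obtain (R)-7; this sense is recalled from precedent, not verified, and is confirmed by chiral HPLC on 7.

**Step 1**
Reactants: 1 6-chlorohexanoyl chloride; 2 N-benzylaniline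
Product: 4 rac-N-benzyl-2-bromo-6-chloro-N-phenylhexanamide, via 2-bromo-6-chlorohexanoyl chloride 3 (not isolated)
Conditions: NBS, HBr (cat.), SOCl2, 70 °C; concentrate; then 2, pyridine, CH2Cl2, 0 °C to rt
Reagents that add atoms: N-bromosuccinimide, O=C1CCC(=O)N1Br
Why: The acid chloride enolises easily, so Hell–Volhard–Zelinsky-type bromination occurs only at C2, and the crude α-bromo acid chloride N-acylates the secondary aniline to give the racemic tertiary α-bromo amide (the centre is left racemic on purpose).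

**Step 2**
Reactants: 4 rac-N-benzyl-2-bromo-6-chloro-N-phenylhexanamide; 5 5-bromo-2-methylpent-2-ene
Product: 7 (2R)-N-benzyl-2-(4-chlorobutyl)-6-methyl-N-phenylhept-5-enamide, via (4-methylpent-3-en-1-yl)zinc bromide 6 (not isolated)
Conditions: 5, Zn dust, I2 (5 mol%), DMI, 70 °C; then 4, NiCl2·glyme (10 mol%), (S)-i-Pr-Pybox (13 mol%), DMI/THF, 0 °C, 24 h
Reagents that add atoms: none
Why: Nickel-catalysed stereoconvergent Negishi alkyl–alkyl coupling in which the normally nucleophilic α-carbon is the electrophile: both enantiomers of 4 give the same planar α-amido radical, and the chiral NiCl2/pybox–alkyl complex captures one face to deliver the homoprenyl group and set (R) at C2 (about 90% ee expected), while the unactivated primary chloride and the trisubstituted alkene do not react at 0 °C.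

**Step 3**
Reactants: 7 (2R)-N-benzyl-2-(4-chlorobutyl)-6-methyl-N-phenylhept-5-enamide
Product: 8 (2R)-2-(4-chlorobutyl)-6-methylhept-5-enal
Conditions: Cp2Zr(H)Cl (1.6 equiv), THF, rt, 30 min; H2O
Reagents that add atoms: none
Why: Schwartz reduction of a tertiary amide: hydrozirconation of the C=O gives a zirconated hemiaminal that releases the aldehyde only on work-up, so there is no over-reduction, the alkyl chloride and the slowly hydrozirconated trisubstituted alkene survive, and the non-basic conditions keep C2 (R).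

**Step 4**
Reactants: 8 (2R)-2-(4-chlorobutyl)-6-methylhept-5-enal
Product: 9 (2R)-2-(4-chlorobutyl)-6-methylhept-5-enoic acid
Conditions: NaClO2, NaH2PO4, 2-methylbut-2-ene, t-BuOH/H2O, 0 °C to rt (crude 8 used at once)
Reagents that add atoms: sodium chlorite NaClO2, [Na+].[O-]Cl=O
Why: Pinnick oxidation converts the α-branched aldehyde to the acid without enolisation, and excess 2-methylbut-2-ene scavenges HOCl so the homoprenyl alkene is not chlorinated.

**Step 5**
Reactants: 9 (2R)-2-(4-chlorobutyl)-6-methylhept-5-enoic acid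
Product: 10 [(5R)-5-carboxy-9-methyldec-8-en-1-yl]triphenylphosphonium iodide
Conditions: PPh3, NaI, MeCN, reflux, 36 h
Reagents that add atoms: triphenylphosphine, c1ccccc1P(c1ccccc1)c1ccccc1; sodium iodide NaI, [Na+].[I-]
Why: In situ Finkelstein exchange gives the primary iodide, which quaternises PPh3 by SN2, while seven-membered lactonisation of the un-ionised acid is slow and the remote stereocentre is not involved.

**Step 6**
Reactants: 11 3-bromofuran; 12 oxetane
Product: 14 3-(furan-3-yl)propan-1-ol, via 3-lithiofuran 13 (not isolated)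
Conditions: n-BuLi, THF, −78 °C; then 12, BF3·OEt2, −78 °C; H2O
Reagents that add atoms: none
Why: Bromine–lithium exchange gives 3-lithiofuran, which holds its position at −78 °C, and BF3-activated oxetane is opened by SN2 at CH2 to append the three-carbon alcohol chain.

**Step 7**
Reactants: 14 3-(furan-3-yl)propan-1-ol
Product: 15 3-(furan-3-yl)propanal
Conditions: Dess–Martin periodinane, CH2Cl2, 0 °C to rt
Reagents that add atoms: none
Why: Dess–Martin oxidation stops cleanly at the aldehyde under near-neutral conditions that the furan tolerates.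

**Step 8**
Reactants: 10 [(5R)-5-carboxy-9-methyldec-8-en-1-yl]triphenylphosphonium iodide; 15 3-(furan-3-yl)propanal
Product: 19 (2R)-2-[(4Z)-7-(furan-3-yl)-4-(hydroxymethyl)hept-4-en-1-yl]-6-methylhept-5-enoic acid, via lithium carboxylate ylide 16 (not isolated), via lithium betaine 17 (not isolated), via β-oxido ylide 18 (not isolated)
Conditions: n-BuLi (2 equiv), THF, −78 to 0 °C; 15, −78 °C; n-BuLi (1 equiv), −78 to −25 °C; (CH2O)n, 0 °C to rt; cold 1 M HCl
Reagents that add atoms: paraformaldehyde (as formaldehyde), C=O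
Why: Wittig–Schlosser β-oxido-ylide olefination (SCOOPY variant): the lithium betaine from 16 and 15 is deprotonated to 18, formaldehyde enters cis to the aldehyde-derived chain (the same facial preference as Schlosser protonation), and loss of Ph3PO with the original aldehyde oxygen gives the trisubstituted alkene with CH2OH cis to the furylethyl chain, i.e. (4Z), while the lithium carboxylate is inert and C2 is untouched.

**Step 9**
Reactants: 19 (2R)-2-[(4Z)-7-(furan-3-yl)-4-(hydroxymethyl)hept-4-en-1-yl]-6-methylhept-5-enoic acid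
Product: 20 (2R)-2-[(4Z)-4-(acetoxymethyl)-7-(furan-3-yl)hept-4-en-1-yl]-6-methylhept-5-enoic acid
Conditions: Ac2O, pyridine, DMAP (cat.), CH2Cl2, 0 °C to rt; aq. NaHCO3, then pH 3
Reagents that add atoms: acetic anhydride, CC(=O)OC(C)=O
Why: DMAP-catalysed O-acetylation of the primary allylic alcohol, with the mixed anhydride formed at the acid hydrolysed again in the aqueous work-up.

**Compound list**
1 | 6-chlorohexanoyl chloride | ClCCCCCC(=O)Cl | starting material
2 | N-benzylaniline | C(Nc1ccccc1)c1ccccc1 | starting material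
3 | 2-bromo-6-chlorohexanoyl chloride (racemic) | ClCCCCC(Br)C(=O)Cl | intermediate
4 | rac-N-benzyl-2-bromo-6-chloro-N-phenylhexanamide | ClCCCCC(Br)C(=O)N(Cc1ccccc1)c1ccccc1 | intermediate
5 | 5-bromo-2-methylpent-2-ene | CC(C)=CCCBr | starting material
6 | (4-methylpent-3-en-1-yl)zinc bromide | CC(C)=CCC[Zn]Br | intermediate
7 | (2R)-N-benzyl-2-(4-chlorobutyl)-6-methyl-N-phenylhept-5-enamide | ClCCCC[C@H](CCC=C(C)C)C(=O)N(Cc1ccccc1)c1ccccc1 | intermediate
8 | (2R)-2-(4-chlorobutyl)-6-methylhept-5-enal | ClCCCC[C@H](CCC=C(C)C)C=O | intermediate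
9 | (2R)-2-(4-chlorobutyl)-6-methylhept-5-enoic acid | ClCCCC[C@H](CCC=C(C)C)C(=O)O | intermediate
10 | [(5R)-5-carboxy-9-methyldec-8-en-1-yl]triphenylphosphonium iodide | c1ccccc1[P+](c1ccccc1)(c1ccccc1)CCCC[C@H](CCC=C(C)C)C(=O)O.[I-] | intermediate
11 | 3-bromofuran | Brc1ccoc1 | starting material
12 | oxetane | C1COC1 | starting material
13 | 3-lithiofuran | [Li]c1ccoc1 | intermediate
14 | 3-(furan-3-yl)propan-1-ol | OCCCc1ccoc1 | intermediate
15 | 3-(furan-3-yl)propanal | O=CCCc1ccoc1 | intermediate
16 | lithium (2R)-6-methyl-2-[4-(triphenyl-λ5-phosphanylidene)butyl]hept-5-enoate | c1ccccc1P(c1ccccc1)(c1ccccc1)=CCCC[C@H](CCC=C(C)C)C(=O)[O-].[Li+] | intermediate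
17 | lithium (2R)-2-[7-(furan-3-yl)-5-oxido-4-(triphenylphosphonio)heptyl]-6-methylhept-5-enoate (diastereomer mixture at the two new centres) | [O-]C(CCc1ccoc1)C(CCC[C@H](CCC=C(C)C)C(=O)[O-])[P+](c1ccccc1)(c1ccccc1)c1ccccc1.[Li+] | intermediate
18 | dilithium (2R)-2-[7-(furan-3-yl)-5-oxido-4-(triphenyl-λ5-phosphanylidene)heptyl]-6-methylhept-5-enoate (epimer mixture at the oxido carbon) | [O-]C(CCc1ccoc1)C(CCC[C@H](CCC=C(C)C)C(=O)[O-])=P(c1ccccc1)(c1ccccc1)c1ccccc1.[Li+].[Li+] | intermediate
19 | (2R)-2-[(4Z)-7-(furan-3-yl)-4-(hydroxymethyl)hept-4-en-1-yl]-6-methylhept-5-enoic acid | OC/C(=C\CCc1ccoc1)CCC[C@H](CCC=C(C)C)C(=O)O | intermediate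
20 | (2R)-2-[(4Z)-4-(acetoxymethyl)-7-(furan-3-yl)hept-4-en-1-yl]-6-methylhept-5-enoic acid | CC(=O)OC/C(=C\CCc1ccoc1)CCC[C@H](CCC=C(C)C)C(=O)O | target

**Totals**
Total steps: 9. Longest linear sequence: 7 (steps 1, 2, 3, 4, 5, 8, 9); steps 6 and 7 form the aldehyde branch.

**Three steps most likely to fail**

Step 2 (stereoconvergent coupling; risks are enantioselectivity with an ω-chloroalkyl electrophile and quality of the homoallylic zinc reagent). The fallback forms the other C2–C bond, with the homoprenyl chain resident on the electrophile. It sets out from 5 and comes back at 7. The lithium enolate of commercial N-benzyl-N-phenylacetamide (LiN(i-Pr)2, THF, −78 °C) is alkylated with 5 to give N-benzyl-6-methyl-N-phenylhept-5-enamide F1. The enolate of F1 is brominated (LiN(i-Pr)2, then BrCCl2CCl2Br, −78 °C) to rac-N-benzyl-2-bromo-6-methyl-N-phenylhept-5-enamide F2. F2 is then coupled with (4-chlorobutyl)zinc bromide F3 (from 1-bromo-4-chlorobutane and Zn in DMI) under NiCl2·glyme and the (R)-ligand; the ligand enantiomer is inverted because the zinc-derived chain is now the lower-ranked one, and this gives 7.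

Step 3 (Schwartz reduction of a hindered N-aryl amide; risks are slow reaction and erosion of ee at the α-branched aldehyde). The fallback avoids the aldehyde altogether. It sets out from 7 and comes back at 9. LiAlH4 (THF, 0 °C) cleaves the anilide reductively to (2R)-2-(4-chlorobutyl)-6-methylhept-5-en-1-ol F4, and Jones oxidation (CrO3, H2SO4, acetone, 0 °C) takes F4 straight to 9.

Step 8 (β-oxido-ylide olefination; risks are solubility of the lithium carboxylate ylide at −78 °C and incomplete second deprotonation). The fallback builds the (Z)-alkene by a Still–Gennari olefination on a chain one carbon shorter. It sets out from 2 (using 6 and 15 as in the main route) and comes back at 19.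
- Commercial 5-chloropentanoyl chloride is brominated as in step 1 to 2-bromo-5-chloropentanoyl chloride F5 and acylates 2 to give rac-N-benzyl-2-bromo-5-chloro-N-phenylpentanamide F6.
- Nickel coupling of F6 with 6 (same (S)-ligand) gives (2S)-N-benzyl-2-(3-chloropropyl)-6-methyl-N-phenylhept-5-enamide F7; the spatial arrangement is the same as in 7, and the descriptor changes only because chloropropyl outranks homoprenyl.
- F7 alkylates methyl 2-[bis(2,2,2-trifluoroethoxy)phosphoryl]acetate (NaH, NaI, DMSO, 50 °C) to methyl (6R)-7-[benzyl(phenyl)amino]-2-[bis(2,2,2-trifluoroethoxy)phosphoryl]-6-(4-methylpent-3-en-1-yl)-7-oxoheptanoate F8.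
- Olefination of F8 with 15 (KN(SiMe3)2, 18-crown-6, THF, −78 °C) gives methyl (2Z)-2-[(4R)-5-[benzyl(phenyl)amino]-4-(4-methylpent-3-en-1-yl)-5-oxopentyl]-5-(furan-3-yl)pent-2-enoate F9.
- i-Bu2AlH (CH2Cl2, −78 °C) reduces the enoate to (2R)-N-benzyl-2-[(4Z)-7-(furan-3-yl)-4-(hydroxymethyl)hept-4-en-1-yl]-6-methyl-N-phenylhept-5-enamide F10.
- KOH in ethylene glycol/H2O (130 °C) hydrolyses the anilide of F10 to 19.

**Further compounds**
F1 | step 2 | N-benzyl-6-methyl-N-phenylhept-5-enamide | CC(C)=CCCCC(=O)N(Cc1ccccc1)c1ccccc1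
F2 | step 2 | rac-N-benzyl-2-bromo-6-methyl-N-phenylhept-5-enamide | CC(C)=CCCC(Br)C(=O)N(Cc1ccccc1)c1ccccc1
F3 | step 2 | (4-chlorobutyl)zinc bromide | ClCCCC[Zn]Br
F4 | step 3 | (2R)-2-(4-chlorobutyl)-6-methylhept-5-en-1-ol | ClCCCC[C@H](CCC=C(C)C)CO
F5 | step 8 | 2-bromo-5-chloropentanoyl chloride (racemic) | ClCCCC(Br)C(=O)Cl
F6 | step 8 | rac-N-benzyl-2-bromo-5-chloro-N-phenylpentanamide | ClCCCC(Br)C(=O)N(Cc1ccccc1)c1ccccc1
F7 | step 8 | (2S)-N-benzyl-2-(3-chloropropyl)-6-methyl-N-phenylhept-5-enamide | ClCCC[C@H](CCC=C(C)C)C(=O)N(Cc1ccccc1)c1ccccc1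
F8 | step 8 | methyl (6R)-7-[benzyl(phenyl)amino]-2-[bis(2,2,2-trifluoroethoxy)phosphoryl]-6-(4-methylpent-3-en-1-yl)-7-oxoheptanoate (epimer mixture at C2) | COC(=O)C(CCC[C@H](CCC=C(C)C)C(=O)N(Cc1ccccc1)c1ccccc1)P(=O)(OCC(F)(F)F)OCC(F)(F)F
F9 | step 8 | methyl (2Z)-2-[(4R)-5-[benzyl(phenyl)amino]-4-(4-methylpent-3-en-1-yl)-5-oxopentyl]-5-(furan-3-yl)pent-2-enoate | COC(=O)/C(=C\CCc1ccoc1)CCC[C@H](CCC=C(C)C)C(=O)N(Cc1ccccc1)c1ccccc1
F10 | step 8 | (2R)-N-benzyl-2-[(4Z)-7-(furan-3-yl)-4-(hydroxymethyl)hept-4-en-1-yl]-6-methyl-N-phenylhept-5-enamide | OC/C(=C\CCc1ccoc1)CCC[C@H](CCC=C(C)C)C(=O)N(Cc1ccccc1)c1ccccc1
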